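**Retrosynthetic overview** (labdane numbering for the ring atoms)

- The target acid comes from its tert-butyl ester by acidolysis, and the 7-en-6-one from a Δ7 bicyclic ester by allylic C–H oxidation at C6, mirroring the late oxygenation in the biosynthesis.
- The Δ7 bicycle comes from an open-chain (2Z,6E,10E)-tetraene ester by one enantioselective proton-initiated bicyclization: ring A (C4–C5) closes first, then ring B (C9–C10), and the cascade ends by loss of H-7. C5, C9 and C10 are all set here. The target belongs to the ent series (mirror image of the sclareol family), so the configuration comes from the chiral acid.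
- The tetraene comes from a (Z)-enol triflate and an acetoxymethylzinc reagent (C13–C16, geometry by retention). The triflate comes from a β-keto ester made from (2E,6E)-farnesyl bromide and the dianion of tert-butyl acetoacetate (C11–C12).

Assumption: the (S)-binaphthol-derived acid of step 4 gives the ent series (its (R)-antipode is taken as the one that leads to the normal series to which natural ambrox belongs); if the sense is the reverse, the (R)-acid is used and nothing else changes.

**Step 1**
Reactants: 1 (2E,6E)-farnesyl bromide; 2 tert-butyl acetoacetate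
Product: 4 tert-butyl (6E,10E)-7,11,15-trimethyl-3-oxohexadeca-6,10,14-trienoate, via acetoacetate dianion 3 (not isolated)
Conditions: 2, NaH (1.1 equiv), THF, 0 °C; n-BuLi (1.05 equiv), 0 °C; then 1, 0 °C → rt; aq NH4Cl
Reagents that add atoms: none
Why: Weiler dianion alkylation, in which the more basic terminal carbanion of the acetoacetate dianion displaces the primary allylic bromide in an SN2 sense without touching the E-alkenes, so the C11–C12 bond forms regioselectively and no stereocentre is involved.

**Step 2**
Reactants: 4 tert-butyl (6E,10E)-7,11,15-trimethyl-3-oxohexadeca-6,10,14-trienoate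
Product: 5 tert-butyl (2Z,6E,10E)-7,11,15-trimethyl-3-(trifluoromethylsulfonyloxy)hexadeca-2,6,10,14-tetraenoate
Conditions: Tf2O (1.5 equiv), sat. aq LiOH, hexanes, 5 °C
Reagents that add atoms: triflic anhydride, O=S(=O)(OS(=O)(=O)C(F)(F)F)C(F)(F)F
Why: Chelation-controlled enol triflation, in which the lithium-chelated enolate of the β-keto ester is trapped on oxygen so that OTf sits cis to the ester (2Z), the geometry later needed for C16, while the biphasic base keeps acid away from the polyene.

**Step 3**
Reactants: 5 tert-butyl (2Z,6E,10E)-7,11,15-trimethyl-3-(trifluoromethylsulfonyloxy)hexadeca-2,6,10,14-tetraenoate; 6 bromomethyl acetate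
Product: 8 tert-butyl (2Z,6E,10E)-3-(acetoxymethyl)-7,11,15-trimethylhexadeca-2,6,10,14-tetraenoate, via (acetoxymethyl)zinc bromide 7 (not isolated)
Conditions: 6, Zn dust, THF–DMSO, 15 °C; then 5, Pd(PPh3)4 (5 mol %), THF, 0 → 25 °C
Reagents that add atoms: none
Why: Negishi coupling, in which zinc inserts into the C–Br bond of the α-acyloxy bromide to give the chelate-stabilised zinc reagent, which transmetalates to the vinylpalladium formed from the activated enol triflate and reductively eliminates with retention of alkene geometry (the CH2OAc group has no β-hydrogen), so CH2OAc ends up cis to the ester.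

**Step 4**
Reactants: 8 tert-butyl (2Z,6E,10E)-3-(acetoxymethyl)-7,11,15-trimethylhexadeca-2,6,10,14-tetraenoate
Product: 9 tert-butyl (13Z)-16-acetoxy-ent-labda-7,13-dien-15-oate (5R,9R,10R)
Conditions: (S)-2-hydroxy-2'-[(2-fluorobenzyl)oxy]-1,1'-binaphthyl (2.2 equiv), SnCl4 (2.0 equiv), toluene, −78 °C, 48 h; chromatography on AgNO3–SiO2
Reagents that add atoms: none
Why: Proposed new method: a biomimetic proton-initiated cationic polyene bicyclization in which the chiral Lewis acid-assisted Brønsted acid protonates one enantiotopic face of the terminal isopropylidene, the chair–chair folded 6E,10E chain closes ring A and then ring B by anti additions (trans ring fusion with the C9 side chain equatorial, so C5, C9 and C10 follow from the face fixed in the first C–C bond formation), and the electron-poor SnCl4-complexed enoate alkene cannot act as a third nucleophile so the C8 cation ends by loss of the axial H-7 to give the Δ7 alkene, the closest known reaction type being the enantioselective cyclization of homofarnesol and of homopolyprenyl arenes by the same class of chiral acid, here extended to proton-loss termination on an ester-bearing tetraene.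

**Step 5**
Reactants: 9 tert-butyl (13Z)-16-acetoxy-ent-labda-7,13-dien-15-oate
Product: 10 tert-butyl (13Z)-16-acetoxy-6-oxo-ent-labda-7,13-dien-15-oate (5R,9R,10S)
Conditions: CrO3 (15 equiv), 3,5-dimethylpyrazole (15 equiv), CH2Cl2, −20 °C, 4 h
Reagents that add atoms: chromium trioxide, O=[Cr](=O)=O
Why: Allylic C–H oxidation with the CrO3·3,5-dimethylpyrazole complex, in which C6 is the only ring methylene allylic to the electron-rich Δ7 alkene and its oxidation gives the conjugated 7-en-6-one, while the enoate alkene, C12 and the hindered tertiary H-9 are electronically or sterically deactivated and the ring-fusion centres are untouched.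

**Step 6**
Reactants: 10 tert-butyl (13Z)-16-acetoxy-6-oxo-ent-labda-7,13-dien-15-oate
Product: 11 (13Z)-16-acetoxy-6-oxo-ent-labda-7,13-dien-15-oic acid (5R,9R,10S; the target)
Conditions: CF3CO2H–CH2Cl2 (1:4), 0 °C → rt, 1 h
Reagents that add atoms: none
Why: Acidolysis of the tert-butyl ester (E1 loss of isobutene) frees the acid under anhydrous conditions that leave the primary acetate, the enone, the 13Z alkene and the three stereocentres unchanged.

**Compound list**

1 | (2E,6E)-farnesyl bromide, (2E,6E)-1-bromo-3,7,11-trimethyldodeca-2,6,10-triene | CC(C)=CCC/C(C)=C/CC/C(C)=C/CBr | starting material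
2 | tert-butyl acetoacetate (tert-butyl 3-oxobutanoate) | CC(=O)CC(=O)OC(C)(C)C | starting material
3 | sodium lithium dianion (1,3-bis-enolate) of tert-butyl acetoacetate | [Na+].[Li+].C=C([O-])C=C([O-])OC(C)(C)C | intermediate
4 | tert-butyl (6E,10E)-7,11,15-trimethyl-3-oxohexadeca-6,10,14-trienoate | CC(C)=CCC/C(C)=C/CC/C(C)=C/CCC(=O)CC(=O)OC(C)(C)C | intermediate
5 | tert-butyl (2Z,6E,10E)-7,11,15-trimethyl-3-(trifluoromethylsulfonyloxy)hexadeca-2,6,10,14-tetraenoate (OTf cis to the ester) | CC(C)=CCC/C(C)=C/CC/C(C)=C/CC/C(OS(=O)(=O)C(F)(F)F)=C/C(=O)OC(C)(C)C | intermediate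
6 | bromomethyl acetate | CC(=O)OCBr | starting material
7 | (acetoxymethyl)zinc bromide | CC(=O)OC[Zn]Br | intermediate
8 | tert-butyl (2Z,6E,10E)-3-(acetoxymethyl)-7,11,15-trimethylhexadeca-2,6,10,14-tetraenoate (CH2OAc cis to the ester) | CC(C)=CCC/C(C)=C/CC/C(C)=C/CC/C(COC(C)=O)=C/C(=O)OC(C)(C)C | intermediate
9 | tert-butyl (13Z)-16-acetoxy-ent-labda-7,13-dien-15-oate; tert-butyl (2Z)-3-(acetoxymethyl)-5-[(1R,4aR,8aR)-2,5,5,8a-tetramethyl-1,4,4a,5,6,7,8,8a-octahydronaphthalen-1-yl]pent-2-enoate; trans-decalin with the C10 methyl and the C9 side chain on one face and H-5 on the other | CC(=O)OC/C(=C\C(=O)OC(C)(C)C)CC[C@@H]1C(C)=CC[C@@H]2C(C)(C)CCC[C@@]12C | intermediate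
10 | tert-butyl (13Z)-16-acetoxy-6-oxo-ent-labda-7,13-dien-15-oate; tert-butyl (2Z)-3-(acetoxymethyl)-5-[(1R,4aR,8aS)-2,5,5,8a-tetramethyl-4-oxo-1,4,4a,5,6,7,8,8a-octahydronaphthalen-1-yl]pent-2-enoate | CC(=O)OC/C(=C\C(=O)OC(C)(C)C)CC[C@@H]1C(C)=CC(=O)[C@@H]2C(C)(C)CCC[C@@]12C | intermediate
11 | (13Z)-16-acetoxy-6-oxo-ent-labda-7,13-dien-15-oic acid; (2Z)-3-(acetoxymethyl)-5-[(1R,4aR,8aS)-2,5,5,8a-tetramethyl-4-oxo-1,4,4a,5,6,7,8,8a-octahydronaphthalen-1-yl]pent-2-enoic acid | CC(=O)OC/C(=C\C(=O)O)CC[C@@H]1C(C)=CC(=O)[C@@H]2C(C)(C)CCC[C@@]12C | target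

**Step count and risks**

Total steps: 6. Longest linear sequence: 6 (from 1 and 2).

The three steps most likely to fail are step 4, step 3 and step 5, in that order.

Step 4 is the least certain. The chiral acid may give only moderate enantiomeric excess, part of the material may stop after ring A, and the Δ8(17) and Δ8(9) alkene isomers may accompany the Δ7 product. The tert-butyl ester must also survive SnCl4 at −78 °C. The fallback changes the initiating electrophile from a proton to an iodonium ion. It sets out from 8, which is treated with N-iodosuccinimide and one equivalent of a chiral binaphthol-derived phosphoramidite promoter (toluene, −40 °C; the promoter enantiomer that leads to the ent series). This closes both rings to tert-butyl (3R,13Z)-16-acetoxy-3-iodo-ent-labda-7,13-dien-15-oate F1, with iodine equatorial, and the bridged iodonium fixes the face of the first ring closure. Radical deiodination (Bu3SnH, AIBN, toluene, 80 °C) then returns the route to 9.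

Step 3 depends on an α-acyloxy zinc reagent that may transmetalate slowly. The product also carries an allylic acetate that zerovalent palladium can ionize, which could scramble the 2Z geometry. The fallback brings in C16 as carbon monoxide and adds the acetate only after the palladium chemistry. It sets out from 5: reductive carbonylation (CO 1 atm, Bu3SnH added slowly, Pd(PPh3)4, THF, 50 °C) gives tert-butyl (2Z,6E,10E)-3-formyl-7,11,15-trimethylhexadeca-2,6,10,14-tetraenoate F2 with retention of geometry. Luche reduction (NaBH4, CeCl3·7H2O, MeOH, −78 °C) gives tert-butyl (2Z,6E,10E)-3-(hydroxymethyl)-7,11,15-trimethylhexadeca-2,6,10,14-tetraenoate F3, whose bulky ester slows lactonization. F3 is acetylated cold and at once (Ac2O, pyridine, DMAP, 0 °C) and so comes back to the route at 8.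

Step 5 may over-oxidize (H-9, C17) or attack C12 of the side chain. The fallback replaces the one-step chromium oxidation by a radical peroxidation followed by base-induced fragmentation. It sets out from 9: t-BuOOH with catalytic CuCl (benzene, 60 °C, Kharasch-type peroxidation) places a peroxide on the allylic ring carbon and gives tert-butyl (6R,13Z)-16-acetoxy-6-(tert-butylperoxy)-ent-labda-7,13-dien-15-oate F4, with the C–O bond on the face opposite the C10 methyl. DBU (CH2Cl2, 25 °C, Kornblum–DeLaMare fragmentation) then removes H-6 and expels tert-butoxide, which returns the route to 10.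

**Further compounds**

F1 | step 4 | tert-butyl (3R,13Z)-16-acetoxy-3-iodo-ent-labda-7,13-dien-15-oate | CC(=O)OC/C(=C\C(=O)OC(C)(C)C)CC[C@@H]1C(C)=CC[C@@H]2C(C)(C)[C@H](I)CC[C@@]12C
F2 | step 3 | tert-butyl (2Z,6E,10E)-3-formyl-7,11,15-trimethylhexadeca-2,6,10,14-tetraenoate | CC(C)=CCC/C(C)=C/CC/C(C)=C/CC/C(C=O)=C/C(=O)OC(C)(C)C
F3 | step 3 | tert-butyl (2Z,6E,10E)-3-(hydroxymethyl)-7,11,15-trimethylhexadeca-2,6,10,14-tetraenoate | CC(C)=CCC/C(C)=C/CC/C(C)=C/CC/C(CO)=C/C(=O)OC(C)(C)C
F4 | step 5 | tert-butyl (6R,13Z)-16-acetoxy-6-(tert-butylperoxy)-ent-labda-7,13-dien-15-oate | CC(=O)OC/C(=C\C(=O)OC(C)(C)C)CC[C@@H]1C(C)=C[C@@H](OOC(C)(C)C)[C@@H]2C(C)(C)CCC[C@@]12C
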